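At late times the D.Q in this flask is the Q that J has given, so the question is how much J a charge must hold for Q to match the X.

    X ⇌ D (K1 = 1.15, k1 = 0.0102 s⁻¹)
    J → Q (k2 = 0.0523 s⁻¹)
    D + Q → D.Q (k3 = 0.687 M⁻¹ s⁻¹)
    J + E → J.E (k4 = 0.141 M⁻¹ s⁻¹)

X 1.0 M; J 1.10 M; E 1.00 M; time 25 min

- the reaction counts as stopped when no species that holds the X changes by six tenths of a point or more over the second half of the time
- run time (flask): 25 min

1. which holds at 25 min: what has brought the reaction to rest, or that it has not come to rest (J has run out first / forward and back rates have come level / all of X has reacted / it is still moving)
2. the D.Q standing at 25 min, as a percentage of the X charged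
3. the D standing at 25 min, as a percentage of the X charged

We turn the question round and suppose that X reacted to the end. Then q, the Q formed, must reach 1.0 M. J leaves by two routes. Let s be the constant of the J + E step over that of the J → Q step, 2.70 M⁻¹. For each Q formed, J loses s[E] to E, which at the charge is 2.70 (the selectivity factor). E therefore falls as exp(−s·q). We call the J bill the J charge needed for Q to reach the X, counting the J that goes to Q and the J that goes to E: 1.93 M. This flask holds 1.10 M, less than the bill by 0.830 M, so we expect J, the limiting reagent, to end the reaction with X unconverted.

Our reckoning sets q plus the E consumed equal to the J charge. One correction from a trial q of 0.500 M gives 0.418 M, so D.Q stands at 41.8%. The remainder is shared between X and D by the equilibrium constant, with a relaxation half-life of 0.606 min, shorter than the time, which puts D at 31.2%.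

The forecast says J has run out first, with D.Q at 42.1% and D at 31%, holding that “J and Q are used up quickly, so the yield is set by how J splits between its two routes”. Its D.Q stands slightly above ours.

The flask gives: J has run out first. At 25.0 min, 0% of the J remains, with D.Q at 42.1% and D at 31.0%. The bill stands above the charge because of the passing of J + E into J.E: the run without that step lifts D.Q from 42.1% to >99.9% and turns the ending, the bill then being 1.0 M, below the charge. In a neighbour flask, like this one but with E at 0.25 M, the bill is 1.23 M, still above its J charge of 1.10 M, and D.Q there reaches 87.4% with 0% of J left.

All constants are made up; the result is computed.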